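**Remark on the chemistry:** vidalol A has no stereogenic element and is achiral, so the route needs no stereocontrol and the structure as drawn is the only stereoisomer.

**Strategy.** Vidalol A is a diarylmethane, and everything rests on cutting the bond between the benzylic CH2 and the ring carbon of the bromophloroglucinol ring that lies between two hydroxyls. The key step is a protecting-group-free, biomimetic Friedel–Crafts benzylation. The catechol ring carries a hydroxyl para to the benzylic carbon, so lanosol (2,3-dibromo-4,5-dihydroxybenzyl alcohol) ionizes under mild acid to a para-quinone methide. This is captured by one of the two symmetry-equivalent C–H carbons of 2-bromophloroglucinol, made strongly nucleophilic by its 1,3,5-trihydroxy pattern. One operation joins both fully functionalized halves and delivers the target directly. Lanosol comes from 5-bromovanillin in three steps, 2-bromophloroglucinol from phloroglucinol in one.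

Key step: step 5

**Route**

Step 1
Reactants: 1 5-bromovanillin (3-bromo-4-hydroxy-5-methoxybenzaldehyde)
Product: 2 5,6-dibromovanillin (2,3-dibromo-4-hydroxy-5-methoxybenzaldehyde)
Conditions: Br2 (1.2 equiv), Fe powder (cat.), AcOH, rt → 50 °C
Reagents that add atoms: bromine, BrBr
Why: Electrophilic aromatic bromination with FeBr3 formed in situ; the position para to the methoxy group is the activated and less hindered one, since the other free position lies between CHO and OMe.

Step 2
Reactants: 2 5,6-dibromovanillin
Product: 3 2,3-dibromo-4,5-dihydroxybenzaldehyde
Conditions: BBr3 (3.5 equiv), CH2Cl2, −78 °C → rt; then H2O, 0 °C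
Reagents that add atoms: none
Why: Lewis-acid-mediated aryl methyl ether cleavage (bromide attacks the O-methyl group of the borane adduct); the aldehyde and the aryl bromides should survive and the catechol is released on hydrolysis.

Step 3
Reactants: 3 2,3-dibromo-4,5-dihydroxybenzaldehyde
Product: 4 lanosol (2,3-dibromo-4,5-dihydroxybenzyl alcohol)
Conditions: NaBH4, THF–H2O, 0 °C, argon; then sat. aq NH4Cl to pH ≈ 6, extraction without alcohols, no heating
Reagents that add atoms: none
Why: Borohydride reduction of an aromatic aldehyde to the benzylic alcohol; the near-neutral, alcohol-free work-up avoids premature ionization of the labile para-hydroxybenzyl alcohol.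

Step 4
Reactants: 5 phloroglucinol (benzene-1,3,5-triol)
Product: 6 2-bromophloroglucinol (2-bromobenzene-1,3,5-triol)
Conditions: 5 (3 equiv), NBS (1.0 equiv, slow addition), THF, −78 → −20 °C; excess 5 removed by chromatography
Reagents that add atoms: N-bromosuccinimide, O=C1CCC(=O)N1Br
Why: Electrophilic aromatic bromination of a highly activated arene whose three C–H positions are equivalent, so only one monobromide is possible; excess arene, low temperature and slow addition should hold the reaction at the mono stage.

Step 5
Reactants: 4 lanosol; 6 2-bromophloroglucinol
Product: 8 vidalol A, via para-quinone methide 7 (not isolated)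
Conditions: 6 (3 equiv), TsOH·H2O (10 mol %), MeCN, 40 °C, argon, slow addition of 4; excess 6 recovered
Reagents that add atoms: none
Why: Brønsted acid ionizes the benzylic C–OH of 4 with push from the hydroxyl para to it, giving para-quinone methide 7 (in equilibrium with its O-protonated benzylic cation), and the C–H carbon of 6 flanked by two hydroxyls adds to the exocyclic methylene in a 1,6-fashion, after which tautomerization rearomatizes both rings. The closest known reaction type is the Friedel–Crafts benzylation of phloroglucinols by 4-hydroxybenzyl alcohols through para-quinone methides. No ring is closed and no stereocentre is formed. The step needs C- over O-alkylation, mono- over bis-benzylation and no self-condensation of 4: phloroglucinols react as carbon nucleophiles and any benzyl ether formed re-ionizes under the acid, the two free positions of 6 are equivalent by symmetry so only one monobenzyl product can arise, the excess of 6 and slow addition of 4 suppress a second benzylation, and the only free ring position of 4 is deactivated by two bromines.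

**Compound list**

1 | 5-bromovanillin (3-bromo-4-hydroxy-5-methoxybenzaldehyde) | O=Cc1cc(OC)c(O)c(Br)c1 | starting material
2 | 5,6-dibromovanillin (2,3-dibromo-4-hydroxy-5-methoxybenzaldehyde) | O=Cc1cc(OC)c(O)c(Br)c1Br | intermediate
3 | 2,3-dibromo-4,5-dihydroxybenzaldehyde | O=Cc1cc(O)c(O)c(Br)c1Br | intermediate
4 | lanosol (2,3-dibromo-4,5-dihydroxybenzyl alcohol) | OCc1cc(O)c(O)c(Br)c1Br | intermediate
5 | phloroglucinol (benzene-1,3,5-triol) | Oc1cc(O)cc(O)c1 | starting material
6 | 2-bromophloroglucinol (2-bromobenzene-1,3,5-triol) | Oc1cc(O)c(Br)c(O)c1 | intermediate
7 | para-quinone methide (2,3-dibromo-6-hydroxy-4-methylidenecyclohexa-2,5-dien-1-one) | C=C1C=C(O)C(=O)C(Br)=C1Br | intermediate (not isolated)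
8 | vidalol A (2-bromo-4-(2,3-dibromo-4,5-dihydroxybenzyl)benzene-1,3,5-triol) | Oc1cc(Cc2c(O)cc(O)c(Br)c2O)c(Br)c(Br)c1O | target

**Step count:** 5 steps in total; longest linear sequence 4 steps (1 → 2 → 3 → 4 → 8).

**Steps most likely to fail**

1. Step 5 (key step). The product still carries one nucleophilic C–H on the phloroglucinol ring and may be benzylated a second time. The acid may also cause loss or migration of bromine on the very electron-rich bromophloroglucinol ring, or cleavage of the new bond by retro-Friedel–Crafts reaction. Fallback: the same bond is formed with all phenols masked as methyl ethers, which are stable to acid and to oxidation. It sets out from 2. O-Methylation (MeI, K2CO3, DMF) should give 2,3-dibromo-4,5-dimethoxybenzaldehyde F1, and NaBH4 reduction (MeOH, 0 °C) should give the stable 2,3-dibromo-4,5-dimethoxybenzyl alcohol F2. Friedel–Crafts benzylation of purchased 2-bromo-1,3,5-trimethoxybenzene (excess) with F2 (cat. TfOH, CH2Cl2, 0 °C) should give 2-bromo-4-(2,3-dibromo-4,5-dimethoxybenzyl)-1,3,5-trimethoxybenzene F3. Exhaustive demethylation of F3 with BBr3 (CH2Cl2, −78 °C → rt) comes back to the route at 8.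

2. Step 4. Bromination of the free triol may run on to di- and tribromide before the starting material is consumed, and the monobromide may be hard to separate and prone to oxidation. Fallback: the bromine is introduced on the trimethyl ether, where monobromination is known to stop cleanly. It sets out from 5. O-Methylation (Me2SO4, K2CO3, acetone, reflux) should give 1,3,5-trimethoxybenzene F4, and NBS (MeCN, 0 °C) should give 2-bromo-1,3,5-trimethoxybenzene F5 (both are also purchasable). Demethylation of F5 with BBr3 (CH2Cl2, −78 °C → rt, cold aqueous quench) comes back to the route at 6.

3. Step 3. The para-hydroxybenzyl alcohol may ionize during work-up or storage and condense with itself to the dibenzyl ether or oligomers, and the catechol may oxidize in the basic borohydride medium. Fallback: the quinone methide precursor is isolated as a stable ether instead of the free alcohol. It sets out from 3. Reduction with NaBH4 in MeOH followed by acidification of the methanolic solution (cat. HCl, rt) should trap the alcohol as lanosol methyl ether (3,4-dibromo-5-(methoxymethyl)benzene-1,2-diol) F6, which can be chromatographed and stored. Used in place of 4 under the conditions of step 5, F6 loses methanol to re-enter the route at para-quinone methide 7 and thence 8.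

**Further compounds**

F1 | step 5 | 2,3-dibromo-4,5-dimethoxybenzaldehyde | O=Cc1cc(OC)c(OC)c(Br)c1Br
F2 | step 5 | 2,3-dibromo-4,5-dimethoxybenzyl alcohol | OCc1cc(OC)c(OC)c(Br)c1Br
F3 | step 5 | 2-bromo-4-(2,3-dibromo-4,5-dimethoxybenzyl)-1,3,5-trimethoxybenzene | COc1cc(Cc2c(OC)cc(OC)c(Br)c2OC)c(Br)c(Br)c1OC
F4 | step 4 | 1,3,5-trimethoxybenzene | COc1cc(OC)cc(OC)c1
F5 | step 4 | 2-bromo-1,3,5-trimethoxybenzene | COc1cc(OC)c(Br)c(OC)c1
F6 | step 3 | lanosol methyl ether (3,4-dibromo-5-(methoxymethyl)benzene-1,2-diol) | COCc1cc(O)c(O)c(Br)c1Br
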